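Its constants are assumed.

If I followed one molecule of target through these set-ups, it stood at a fork at each moment: in the birch tank it could leave or die as side product, and in the elm flask it could stay or die as side product.

    starting material + 2 target → 3 target (k1 = 4.0 /M²/min)
    starting material → target (k2 = 1.6 × 10⁻⁶ /min)
    starting material + target → side product (k3 = 0.088 /M/min)

the same everywhere: starting material 0.050 M
- birch: one stirred flow tank at steady state, fed with the mixture as stated, mean residence time 8.0 h
- elm: everything together in a closed stirred flask, run for 8.0 h; time 8.0 h

- in percentages every species weighs as the starting material in it: one side product counts as two
- where a step has two of a species, its rate is k times that concentration squared, and two are used at each turn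
- the stated concentrations are those of everything mixed, before any reaction; amounts are the same in each set-up
- run time (elm): 8.0 h

- the set-up with the highest share of target in all that became target or side product, at the outlet or at the end ("none" if the first two lie within 2 percentage points) (birch / elm / none)
- share of target in all that became target or side product, at the outlet or at the end, birch
- share of target in all that became target or side product, at the outlet or at the end, elm

**The life.** With starting material near its charge, the side reaction was pseudo-first-order in target. Its rate per target molecule gave 3.79 h, and this, the mean time before the side reaction takes a target molecule at the charged level of starting material, is the target's life.

**First doubt.** The autocatalytic step might ignite. Per target molecule it outruns the side reaction only above a target fraction of 44.0%. But the uncatalysed feed, set against the side reaction, gave a balance level of target of 0.0364% of the charge, far below that. I dropped the autocatalytic step.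

**Second doubt.** The life might drift as starting material went. But the half-life of starting material by the uncatalysed step is 300 d. With the side reaction also taking starting material, at the rate of the uncatalysed step as the balance level implies, that half-life is 150 d, far longer than the run. I kept the life constant.

**Counting lives.** Each set-up lasted n = 2.11 lives. In the birch tank, the odds of dying against leaving were n to one. Weighing survivors at one and the dead at two gave 19.1%. In the elm flask, target climbed to 0.879 of its level, and side product held n minus that, in the same unit, weighing two. That gave 26.3%, so I expected elm ahead by 7.2 percentage points, more than the margin.

**The forecast.** It named elm, with 19.1% for birch and 26.3% for elm. Its ground: “the flask has less target early on and so loses less to side product”.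

**The result.** Elm gave 26.3% and birch 19.2%, so elm led. In elm, the half-life of target by the side reaction was 2.6 h, far shorter than the 300 d of starting material by the uncatalysed step. Elm held 0.0320% target beside 99.9% starting material at 8.00 h. Elm left until 20 h ran 5.28 lives, which reckons to 10.4%, and that flask gave 10.4%.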